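**Retrosynthetic overview**

1. Numbering: ring A = C1(OH)–C2–C3(Cl)–C4(CH3, side chain)–C5–C10(CH3); ring B = C5–C6–C7=C8(C12 ester)–C9(C11 aldehyde)–C10; β is the face of the C10 methyl. The strategy rests on the 1,3-pair of the axial 1α-hydroxyl and the equatorial 3β-chloride across the C2 methylene of ring A, next to quaternary C4.
2. Key disconnection: C1–C2 and C3–Cl, a Prins cyclisation of a C1 aldehyde (on C10) onto a C3=C2 vinyl group (on C4) that is ended by chloride. Ring A is the second ring to form.
3. Endgame after ring closure: arm ester → C(CH3)2OH, C8 enol triflate → C12 methyl ester (Pd/CO/MeOH), C11 silyl ether → aldehyde last.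
4. C4 (CH3, vinyl, arm) is set by a Johnson–Claisen rearrangement of a (Z)-allylic alcohol made from a C5 ynoate and Me2CuLi. The arm is lengthened to an enoate before ring closure so that no carbonyl oxygen can reach C3 in the key step.
5. Ring B is formed first by a catalytic asymmetric Diels–Alder reaction of ethyl (E)-2-methyl-4-oxobut-2-enoate with a (Z)-1-silyloxymethyl-2-silyloxybutadiene, which sets C5, C9 and C10.

Key step: step 18

Assumption: the diene must add to the re face at C5 (the formyl-bearing carbon) of enal 4; the (S)-configured oxazaborolidinium catalyst is taken to do this on the usual formyl C–H···O binding picture, and its mirror image is used if the sense proves opposite.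

**Route**

Step 1
Reactants: 1 2,2-dimethoxyacetaldehyde; 2 ethyl 2-(triphenylphosphoranylidene)propanoate
Product: 3 ethyl (E)-4,4-dimethoxy-2-methylbut-2-enoate
Conditions: CH2Cl2, rt (1 used as its 60% aqueous solution)
Reagents that add atoms: ethyl 2-(triphenylphosphoranylidene)propanoate (2) CCOC(=O)C(C)=P(c1ccccc1)(c1ccccc1)c1ccccc1
Why: Wittig olefination; the stabilised α-methyl ylide reacts with the free aldehyde and should give the (E)-enoate (ester trans to the acetal carbon).

Step 2
Reactants: 3 ethyl (E)-4,4-dimethoxy-2-methylbut-2-enoate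
Product: 4 ethyl (E)-2-methyl-4-oxobut-2-enoate
Conditions: Amberlyst-15, acetone/H2O, rt
Reagents that add atoms: water O
Why: Acid-catalysed acetal hydrolysis unmasks the aldehyde; the E geometry (formyl trans to ester) is the stable one and should be kept.

Step 3
Reactants: 5 propane-1,3-diol
Product: 6 3-(tert-butyldiphenylsilyloxy)propan-1-ol
Conditions: 5 (4 equiv), TBDPSCl (1 equiv), imidazole, CH2Cl2, 0 °C → rt
Reagents that add atoms: tert-butyl(chloro)diphenylsilane CC(C)(C)[Si](Cl)(c1ccccc1)c1ccccc1
Why: Silyl ether formation; the excess of diol makes monosilylation the main outcome.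

Step 4
Reactants: 6 3-(tert-butyldiphenylsilyloxy)propan-1-ol
Product: 7 3-(tert-butyldiphenylsilyloxy)propanal
Conditions: Dess–Martin periodinane, CH2Cl2, rt
Reagents that add atoms: none
Why: Dess–Martin oxidation of the primary alcohol to the aldehyde leaves the silyl ether untouched.

Step 5
Reactants: 7 3-(tert-butyldiphenylsilyloxy)propanal; 8 vinylmagnesium bromide
Product: 9 5-(tert-butyldiphenylsilyloxy)pent-1-en-3-ol (racemic)
Conditions: THF, −78 → 0 °C; aq NH4Cl
Reagents that add atoms: vinylmagnesium bromide (8) C=C[Mg]Br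
Why: Grignard 1,2-addition to the aldehyde; the carbinol centre is oxidised in the next step, so its configuration does not matter.

Step 6
Reactants: 9 5-(tert-butyldiphenylsilyloxy)pent-1-en-3-ol
Product: 10 5-(tert-butyldiphenylsilyloxy)pent-1-en-3-one
Conditions: Dess–Martin periodinane, CH2Cl2, 0 °C
Reagents that add atoms: none
Why: Dess–Martin oxidation of the allylic alcohol gives the vinyl ketone under non-basic conditions that avoid β-elimination of the silyloxy group.

Step 7
Reactants: 10 5-(tert-butyldiphenylsilyloxy)pent-1-en-3-one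
Product: 11 (Z)-1-(tert-butyldiphenylsilyloxy)-3-(triisopropylsilyloxy)penta-2,4-diene
Conditions: TIPSOTf, Et3N, CH2Cl2, 0 °C
Reagents that add atoms: triisopropylsilyl trifluoromethanesulfonate CC(C)[Si](OS(=O)(=O)C(F)(F)F)(C(C)C)C(C)C
Why: Soft enolisation (silyl triflate and amine) can occur only toward the CH2 side and gives the 2-silyloxydiene; the (Z)-enol ether, with CH2OTBDPS cis to oxygen and so on the outside of the s-cis diene, is the expected major isomer.

Step 8
Reactants: 4 ethyl (E)-2-methyl-4-oxobut-2-enoate; 11 (Z)-1-(tert-butyldiphenylsilyloxy)-3-(triisopropylsilyloxy)penta-2,4-diene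
Product: 12 ring B aldehyde: cyclohexene C5–C10 with C7=C8 as TIPS enol ether (OTIPS on C8), C9 CH2OTBDPS (β), C10 CH3 (β) and CO2Et (α), C5 CHO (β, 5α-H)
Conditions: (S)-3,3-diphenyl-1-(o-tolyl)tetrahydro-1H,3H-pyrrolo[1,2-c][1,3,2]oxazaborole (20 mol %), Tf2NH (18 mol %), 11 (1.5 equiv), CH2Cl2, −78 → −40 °C
Reagents that add atoms: none
Why: Catalytic asymmetric Diels–Alder reaction: the boron cation binds the formyl group, the enol ether carbon C9 (nucleophilic terminus) joins C10 (β to formyl) and C6 joins C5, so the formyl group ends para to the C8 oxygen; the formyl-endo transition state puts C11, the C10 methyl and the C5 formyl cis and the ester trans, and shielding of one enal face by the catalyst sets C5, C9 and C10 in the absolute sense.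

Step 9
Reactants: 12 ring B aldehyde; 13 dimethyl (1-diazo-2-oxopropyl)phosphonate
Product: 14 ring B alkyne: as 12 with C5 carrying ethynyl (C4≡C3H) in place of CHO
Conditions: K2CO3, MeOH, 0 °C → rt
Reagents that add atoms: dimethyl (1-diazo-2-oxopropyl)phosphonate (13) COP(=O)(OC)C(=[N+]=[N-])C(C)=O
Why: Ohira–Bestmann (Seyferth–Gilbert) homologation turns the aldehyde into the terminal alkyne under mild carbonate base, chosen to leave C5 and the TIPS enol ether intact.

Step 10
Reactants: 14 ring B alkyne; 15 methyl chloroformate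
Product: 17 ring B ynoate: C5–C4≡C3–C2O2Me, via lithium acetylide 16 (not isolated)
Conditions: LDA, THF, −78 °C; then ClCO2Me, −78 → −40 °C
Reagents that add atoms: methyl chloroformate (15) COC(=O)Cl
Why: Deprotonation of the terminal alkyne and C-acylation of the lithium acetylide with the chloroformate; the neopentyl C10 ester has no α-hydrogen and is not attacked by the amide base.

Step 11
Reactants: 17 ring B ynoate; 18 lithium dimethylcuprate
Product: 19 ring B (Z)-enoate: C5–C4(CH3)=C3H–CO2Me with C5 and CO2Me cis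
Conditions: Me2CuLi (from MeLi and CuI), THF, −78 °C; MeOH at −78 °C
Reagents that add atoms: lithium dimethylcuprate (18) [Li+].C[Cu-]C
Why: syn-Carbocupration of the ynoate and protonation with retention place the new methyl trans to the ester, so C5 and the ester are cis, the (Z)-geometry needed for allylic 1,3-strain control in step 14.

Step 12
Reactants: 19 ring B (Z)-enoate
Product: 21 C7=C8 enol triflate of the (Z)-enoate, via cesium enolate 20 (not isolated)
Conditions: CsF, PhNTf2, DME, rt
Reagents that add atoms: N-phenylbis(trifluoromethanesulfonimide) O=S(=O)(N(c1ccccc1)S(=O)(=O)C(F)(F)F)C(F)(F)F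
Why: Fluoride cleaves the silyl enol ether (far faster than the alkyl silyl ether) and the regiodefined C8 enolate is trapped on oxygen by PhNTf2, which should give the C7=C8 enol triflate without enolate equilibration.

Step 13
Reactants: 21 enol triflate (Z)-enoate
Product: 22 (Z)-allylic alcohol: C5–C4(CH3)=C3H–C2H2OH, C10 CO2Et retained
Conditions: i-Bu2AlH (2.2 equiv), CH2Cl2, −78 °C; Rochelle salt
Reagents that add atoms: none
Why: i-Bu2AlH 1,2-reduction of the conjugated methyl ester to the allylic alcohol; the α-quaternary, doubly flanked C10 ethyl ester should react far more slowly at −78 °C, and the enol triflate is inert to the hydride.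

Step 14
Reactants: 22 (Z)-allylic alcohol; 23 triethyl orthoacetate
Product: 26 diester with quaternary C4 bearing CH3, vinyl (C3H=C2H2) and CH2CO2Et, via mixed orthoester 24 (not isolated), via ketene acetal 25 (not isolated)
Conditions: MeC(OEt)3 (excess), EtCO2H (cat.), xylene, 140 °C, EtOH distilled off
Reagents that add atoms: triethyl orthoacetate (23) CCOC(C)(OCC)OCC
Why: Johnson–Claisen rearrangement: allylic 1,3-strain from the cis CH2O group holds the C5–H bond in the alkene plane, and the ketene acetal carbon should bond to the C4 face flanked by C6H2 and not by quaternary C10, which gives the target configuration at C4 (arm α and methyl β once the new vinyl group is turned toward C1).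

Step 15
Reactants: 26 diester
Product: 27 diol: C10 CH2OH (C1) and C4 CH2CH2OH
Conditions: i-Bu2AlH (6 equiv), CH2Cl2, −78 → 0 °C; Rochelle salt
Reagents that add atoms: none
Why: Exhaustive i-Bu2AlH reduction of both esters (the hindered C10 ester needs 0 °C) gives the diol; the enol triflate tolerates the reagent.

Step 16
Reactants: 27 diol
Product: 28 dialdehyde: C10 CHO (C1) and C4 CH2CHO
Conditions: Dess–Martin periodinane (3 equiv), CH2Cl2, 0 °C → rt; used crude
Reagents that add atoms: none
Why: Double Dess–Martin oxidation under neutral conditions gives the dialdehyde, which is used at once to avoid aldol reactions of the enolisable arm aldehyde.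

Step 17
Reactants: 28 dialdehyde; 29 methyl (triphenylphosphoranylidene)acetate
Product: 30 Prins precursor: ring B with C7=C8 enol triflate, C9 CH2OTBDPS, C10 (CH3)(CHO), C5–C4(CH3)(vinyl)(CH2CH=CHCO2Me, E)
Conditions: Ph3P=CHCO2Me (1.05 equiv), CH2Cl2, 0 °C → rt
Reagents that add atoms: methyl (triphenylphosphoranylidene)acetate (29) COC(=O)C=P(c1ccccc1)(c1ccccc1)c1ccccc1
Why: Wittig olefination with a stabilised ylide: the CH2CHO aldehyde reacts while the α-quaternary, doubly flanked C1 aldehyde is too hindered, and the new C=C should be E.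

Step 18
Reactants: 30 Prins precursor; 31 tin tetrachloride
Product: 32 trans-decalin 1α-ol 3β-chloride with 4β-CH3, 4α-CH2CH=CHCO2Me, C7=C8 enol triflate and C9 CH2OTBDPS
Conditions: SnCl4 (2.5 equiv), CH2Cl2, −78 → −40 °C; aq NaHCO3
Reagents that add atoms: tin tetrachloride (31) Cl[Sn](Cl)(Cl)Cl
Why: Proposed new method: SnCl4 binds the C1 aldehyde and the terminal vinyl carbon C2 attacks it through a chair transition state (6-endo with respect to the alkene, the only mode that avoids a primary cation), while chloride carried by SnCl5− adds to C3 anti to the forming C1–C2 bond, so C1–C2 and C3–Cl are made in one event and ring A closes as a trans-decalin, the only fusion that the trans C1 and C4 groups on ring B allow. The closest known reaction type is the Lewis acid (SnCl4, TiCl4, Me2AlCl) Prins cyclisation of hex-5-enals to 3-chlorocyclohexanols; it is new here because the alkene is an unactivated vinyl group on quaternary C4. C1 is controlled by peri strain: an equatorial tin-bound oxygen would sit against the C9 CH2OTBDPS group (whose bulky silyl ether should not chelate tin), so oxygen goes axial (1α); C3 is controlled by the anti addition, which places chloride antiperiplanar to the C1–C2 ring bond, that is equatorial (3β). The step needs chloride delivery to be faster than migration of the axial C4 methyl or of the C4–C5 bond to the developing C3 cation; low temperature, excess SnCl4 as chloride carrier and the concerted anti addition are meant to secure this, and C4 carries no hydrogen, so no ene pathway exists. The substrate secures chemoselectivity: the enoate arm and the enol triflate are electron-poor alkenes that do not attack the aldehyde, and no carbonyl oxygen can reach C3 through a five- or six-membered ring, which is why the arm is a four-carbon enoate and not an acetate.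

Step 19
Reactants: 32 chlorohydrin enoate; 33 methylmagnesium bromide
Product: 35 chlorohydrin with side chain CH2CH=CH–C(CH3)2OH (E), via enone 34 (not isolated)
Conditions: MeMgBr (5 equiv), THF, −40 → 0 °C; aq NH4Cl
Reagents that add atoms: methylmagnesium bromide (33) C[Mg]Br
Why: Double Grignard 1,2-addition to the methyl ester (through the enone) gives the tertiary allylic alcohol; the C1 hydroxyl is carried as its magnesium alkoxide, and the enol triflate and the equatorial neopentyl chloride should not react with the Grignard reagent below 0 °C.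

Step 20
Reactants: 35 tertiary alcohol enol triflate; 36 carbon monoxide; 37 methanol
Product: 38 C12 methyl ester with C11 OTBDPS
Conditions: Pd(OAc)2 (10 mol %), dppp, CO (1 atm), Et3N, MeOH/DMF, 50 °C
Reagents that add atoms: carbon monoxide (36) [C-]#[O+]; methanol (37) CO
Why: Palladium-catalysed methoxycarbonylation: zerovalent palladium inserts into the C8–OTf bond, CO insertion and methanolysis give the C12 methyl ester; the alkyl chloride and the free hydroxyls are inert.

Step 21
Reactants: 38 C12 methyl ester with C11 OTBDPS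
Product: 39 C11 primary alcohol (triol ester)
Conditions: HF·pyridine, pyridine, THF, 0 °C → rt; used without delay
Reagents that add atoms: none
Why: Fluoride-mediated desilylation under buffered, weakly acidic conditions frees the C11 hydroxyl without forming an alkoxide, which should keep lactonisation onto the C12 ester and ionisation of the tertiary allylic alcohol in check.

Step 22
Reactants: 39 triol ester
Product: 40 target CNP0167913.1
Conditions: TEMPO (20 mol %), PhI(OAc)2 (1.2 equiv), CH2Cl2, rt
Reagents that add atoms: none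
Why: Oxoammonium (TEMPO) oxidation with PhI(OAc)2 is selective for the primary C11 alcohol over the hindered axial C1 alcohol and the tertiary alcohol, and its near-neutral conditions should leave the epimerisable C9 centre of the β,γ-unsaturated aldehyde intact.

**Compound list**

1 | 2,2-dimethoxyacetaldehyde | COC(OC)C=O | starting material
2 | ethyl 2-(triphenylphosphoranylidene)propanoate | CCOC(=O)C(C)=P(c1ccccc1)(c1ccccc1)c1ccccc1 | starting material
3 | ethyl (E)-4,4-dimethoxy-2-methylbut-2-enoate | CCOC(=O)/C(C)=C/C(OC)OC | intermediate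
4 | ethyl (E)-2-methyl-4-oxobut-2-enoate | CCOC(=O)/C(C)=C/C=O | intermediate
5 | propane-1,3-diol | OCCCO | starting material
6 | 3-(tert-butyldiphenylsilyloxy)propan-1-ol | OCCCO[Si](c1ccccc1)(c1ccccc1)C(C)(C)C | intermediate
7 | 3-(tert-butyldiphenylsilyloxy)propanal | O=CCCO[Si](c1ccccc1)(c1ccccc1)C(C)(C)C | intermediate
8 | vinylmagnesium bromide | C=C[Mg]Br | starting material
9 | 5-(tert-butyldiphenylsilyloxy)pent-1-en-3-ol (racemic) | C=CC(O)CCO[Si](c1ccccc1)(c1ccccc1)C(C)(C)C | intermediate
10 | 5-(tert-butyldiphenylsilyloxy)pent-1-en-3-one | C=CC(=O)CCO[Si](c1ccccc1)(c1ccccc1)C(C)(C)C | intermediate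
11 | (Z)-1-(tert-butyldiphenylsilyloxy)-3-(triisopropylsilyloxy)penta-2,4-diene | C=C/C(O[Si](C(C)C)(C(C)C)C(C)C)=C/CO[Si](c1ccccc1)(c1ccccc1)C(C)(C)C | intermediate
12 | ring B aldehyde (C8 OTIPS enol ether, C9 β-CH2OTBDPS, C10 β-CH3/α-CO2Et, C5 β-CHO) | CC(C)[Si](C(C)C)(C(C)C)OC1=CC[C@@H](C=O)[C@](C)(C(=O)OCC)[C@H]1CO[Si](c1ccccc1)(c1ccccc1)C(C)(C)C | intermediate
13 | dimethyl (1-diazo-2-oxopropyl)phosphonate | COP(=O)(OC)C(=[N+]=[N-])C(C)=O | starting material
14 | ring B alkyne (C5 ethynyl) | CC(C)[Si](C(C)C)(C(C)C)OC1=CC[C@@H](C#C)[C@](C)(C(=O)OCC)[C@H]1CO[Si](c1ccccc1)(c1ccccc1)C(C)(C)C | intermediate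
15 | methyl chloroformate | COC(=O)Cl | starting material
16 | lithium acetylide of 14 (not isolated) | CC(C)[Si](C(C)C)(C(C)C)OC1=CC[C@@H](C#C[Li])[C@](C)(C(=O)OCC)[C@H]1CO[Si](c1ccccc1)(c1ccccc1)C(C)(C)C | intermediate
17 | ring B ynoate (C5–C≡C–CO2Me) | CC(C)[Si](C(C)C)(C(C)C)OC1=CC[C@@H](C#CC(=O)OC)[C@](C)(C(=O)OCC)[C@H]1CO[Si](c1ccccc1)(c1ccccc1)C(C)(C)C | intermediate
18 | lithium dimethylcuprate | [Li+].C[Cu-]C | starting material
19 | ring B (Z)-enoate (C5 cis to CO2Me) | CC(C)[Si](C(C)C)(C(C)C)OC1=CC[C@@H](/C(C)=C\C(=O)OC)[C@](C)(C(=O)OCC)[C@H]1CO[Si](c1ccccc1)(c1ccccc1)C(C)(C)C | intermediate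
20 | cesium C8 enolate of 19 (not isolated) | [Cs+].[O-]C1=CC[C@@H](/C(C)=C\C(=O)OC)[C@](C)(C(=O)OCC)[C@H]1CO[Si](c1ccccc1)(c1ccccc1)C(C)(C)C | intermediate
21 | C7=C8 enol triflate of the (Z)-enoate | O=S(=O)(OC1=CC[C@@H](/C(C)=C\C(=O)OC)[C@](C)(C(=O)OCC)[C@H]1CO[Si](c1ccccc1)(c1ccccc1)C(C)(C)C)C(F)(F)F | intermediate
22 | (Z)-allylic alcohol (C5–C4(CH3)=C3H–C2H2OH) | O=S(=O)(OC1=CC[C@@H](/C(C)=C\CO)[C@](C)(C(=O)OCC)[C@H]1CO[Si](c1ccccc1)(c1ccccc1)C(C)(C)C)C(F)(F)F | intermediate
23 | triethyl orthoacetate | CCOC(C)(OCC)OCC | starting material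
24 | mixed orthoester of 22 (not isolated) | O=S(=O)(OC1=CC[C@@H](/C(C)=C\COC(C)(OCC)OCC)[C@](C)(C(=O)OCC)[C@H]1CO[Si](c1ccccc1)(c1ccccc1)C(C)(C)C)C(F)(F)F | intermediate
25 | ketene acetal of 22 (not isolated) | O=S(=O)(OC1=CC[C@@H](/C(C)=C\COC(=C)OCC)[C@](C)(C(=O)OCC)[C@H]1CO[Si](c1ccccc1)(c1ccccc1)C(C)(C)C)C(F)(F)F | intermediate
26 | diester with quaternary C4 (CH3, vinyl, CH2CO2Et) | O=S(=O)(OC1=CC[C@@H]([C@](C)(CC(=O)OCC)C=C)[C@](C)(C(=O)OCC)[C@H]1CO[Si](c1ccccc1)(c1ccccc1)C(C)(C)C)C(F)(F)F | intermediate
27 | diol (C1 CH2OH, arm CH2CH2OH) | O=S(=O)(OC1=CC[C@@H]([C@](C)(CCO)C=C)[C@](C)(CO)[C@H]1CO[Si](c1ccccc1)(c1ccccc1)C(C)(C)C)C(F)(F)F | intermediate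
28 | dialdehyde (C1 CHO, arm CH2CHO) | O=S(=O)(OC1=CC[C@@H]([C@](C)(CC=O)C=C)[C@](C)(C=O)[C@H]1CO[Si](c1ccccc1)(c1ccccc1)C(C)(C)C)C(F)(F)F | intermediate
29 | methyl (triphenylphosphoranylidene)acetate | COC(=O)C=P(c1ccccc1)(c1ccccc1)c1ccccc1 | starting material
30 | Prins precursor (C1 aldehyde, C4 vinyl, (E)-enoate arm, enol triflate, C11 OTBDPS) | O=S(=O)(OC1=CC[C@@H]([C@](C)(C/C=C/C(=O)OC)C=C)[C@](C)(C=O)[C@H]1CO[Si](c1ccccc1)(c1ccccc1)C(C)(C)C)C(F)(F)F | intermediate
31 | tin tetrachloride | Cl[Sn](Cl)(Cl)Cl | starting material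
32 | trans-decalin 1α-ol 3β-chloride (enoate arm, enol triflate, C11 OTBDPS) | O=S(=O)(OC1=CC[C@H]2[C@](C)(C/C=C/C(=O)OC)[C@@H](Cl)C[C@H](O)[C@]2(C)[C@H]1CO[Si](c1ccccc1)(c1ccccc1)C(C)(C)C)C(F)(F)F | intermediate
33 | methylmagnesium bromide | C[Mg]Br | starting material
34 | enone-arm chlorohydrin (not isolated; drawn in neutral form) | O=S(=O)(OC1=CC[C@H]2[C@](C)(C/C=C/C(C)=O)[C@@H](Cl)C[C@H](O)[C@]2(C)[C@H]1CO[Si](c1ccccc1)(c1ccccc1)C(C)(C)C)C(F)(F)F | intermediate
35 | chlorohydrin with (E)-CH2CH=CH–C(CH3)2OH side chain, enol triflate | O=S(=O)(OC1=CC[C@H]2[C@](C)(C/C=C/C(C)(C)O)[C@@H](Cl)C[C@H](O)[C@]2(C)[C@H]1CO[Si](c1ccccc1)(c1ccccc1)C(C)(C)C)C(F)(F)F | intermediate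
36 | carbon monoxide | [C-]#[O+] | starting material
37 | methanol | CO | starting material
38 | C12 methyl ester, C11 OTBDPS | COC(=O)C1=CC[C@H]2[C@](C)(C/C=C/C(C)(C)O)[C@@H](Cl)C[C@H](O)[C@]2(C)[C@H]1CO[Si](c1ccccc1)(c1ccccc1)C(C)(C)C | intermediate
39 | C11 primary alcohol (triol ester) | COC(=O)C1=CC[C@H]2[C@](C)(C/C=C/C(C)(C)O)[C@@H](Cl)C[C@H](O)[C@]2(C)[C@H]1CO | intermediate
40 | CNP0167913.1: methyl (1S,3S,4S,5R,9R,10S)-3-chloro-9-formyl-1-hydroxy-4-[(E)-4-hydroxy-4-methylpent-2-enyl]-4,10-dimethyl-Δ7-octalin-8-carboxylate (overview numbering) | COC(=O)C1=CC[C@H]2[C@](C)(C/C=C/C(C)(C)O)[C@@H](Cl)C[C@H](O)[C@]2(C)[C@H]1C=O | target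

**Step count and risks**

Total steps: 22. Longest linear sequence: 20 steps (steps 3–22, from propane-1,3-diol).

Steps most likely to fail:

1. Step 18 (the labelled step). What may go wrong: the developing C3 cation rearranges (1,2-shift of the C4 methyl or of the C4–C5 bond, or proton loss from C2) before chloride arrives, or oxygen ends up equatorial at C1. The fallback uses known reactions and closes ring A without a C3 cation. It sets out from 30: vinylmagnesium bromide adds to the C1 aldehyde at −78 °C to give the divinyl carbinol F1 (both C1 epimers); ring-closing metathesis with the second-generation Grubbs catalyst joins the two vinyl groups to the ring A cyclohexenol F2; Dess–Martin oxidation gives the ring A enone F3 (C1 ketone, C2=C3); anhydrous HCl in CH2Cl2 at 0 °C adds reversibly in conjugate fashion, so that chloride should settle in the equatorial 3β position of the β-chloro ketone F4; LiBH(s-Bu)3 (1.1 equiv, THF, −78 °C) then delivers hydride from the equatorial side to give the axial 1α-alcohol, which is 32, where the route is rejoined.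

2. Step 8. What may go wrong: bond formation between the substituted diene terminus C9 and the fully substituted C10 is slow, so the acid-sensitive diene decomposes (loss of the allylic silyloxy group, cleavage of the enol ether) or endo and facial selectivity erode. The fallback replaces catalyst control by auxiliary control. It sets out from 4: Pinnick oxidation (NaClO2, NaH2PO4, 2-methyl-2-butene) gives the acid F5; pivaloyl chloride/Et3N and then the lithium salt of (R)-4-benzyloxazolidin-2-one give the imide F6; Diels–Alder reaction with 11 promoted by Et2AlCl at −78 °C (aluminium chelate, s-cis acyl group, diene approaching the face away from benzyl, which is the re face at C5) gives the auxiliary-bearing adduct F7; LiBH4 cleaves the imide to the C5 primary alcohol F8 and frees the auxiliary; Dess–Martin oxidation gives 12, where the route is rejoined.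

3. Step 21. What may go wrong: the freed C11 hydroxyl closes onto the neighbouring C12 methyl ester to form the 11,12-lactone before it can be oxidised. The fallback changes the order of events so that a hydroxy ester never exists. It sets out from 35: HF·pyridine gives the C11 alcohol enol triflate F9; TEMPO/PhI(OAc)2 gives the C11 aldehyde enol triflate F10; methoxycarbonylation under weakly basic conditions (Pd(OAc)2, dppp, CO, MeOH, 2,6-lutidine, DMF, rt) then gives 40 directly.

Further compounds
F1 | step 18 | divinyl carbinol (C1 CH(OH)CH=CH2, both epimers) | O=S(=O)(OC1=CC[C@@H]([C@](C)(C/C=C/C(=O)OC)C=C)[C@](C)(C(O)C=C)[C@H]1CO[Si](c1ccccc1)(c1ccccc1)C(C)(C)C)C(F)(F)F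
F2 | step 18 | ring A cyclohexenol (C1 OH, C2=C3) | O=S(=O)(OC1=CC[C@H]2[C@](C)(C/C=C/C(=O)OC)C=CC(O)[C@]2(C)[C@H]1CO[Si](c1ccccc1)(c1ccccc1)C(C)(C)C)C(F)(F)F
F3 | step 18 | ring A enone (C1 ketone, C2=C3) | O=S(=O)(OC1=CC[C@H]2[C@](C)(C/C=C/C(=O)OC)C=CC(=O)[C@]2(C)[C@H]1CO[Si](c1ccccc1)(c1ccccc1)C(C)(C)C)C(F)(F)F
F4 | step 18 | 3β-chloro C1 ketone | O=S(=O)(OC1=CC[C@H]2[C@](C)(C/C=C/C(=O)OC)[C@@H](Cl)CC(=O)[C@]2(C)[C@H]1CO[Si](c1ccccc1)(c1ccccc1)C(C)(C)C)C(F)(F)F
F5 | step 8 | (E)-4-ethoxy-3-methyl-4-oxobut-2-enoic acid | CCOC(=O)/C(C)=C/C(=O)O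
F6 | step 8 | (R)-4-benzyl-3-[(E)-4-ethoxy-3-methyl-4-oxobut-2-enoyl]oxazolidin-2-one | CCOC(=O)/C(C)=C/C(=O)N1[C@H](Cc2ccccc2)COC1=O
F7 | step 8 | auxiliary-bearing ring B adduct (C5 acyl oxazolidinone) | CC(C)[Si](C(C)C)(C(C)C)OC1=CC[C@@H](C(=O)N2[C@H](Cc3ccccc3)COC2=O)[C@](C)(C(=O)OCC)[C@H]1CO[Si](c1ccccc1)(c1ccccc1)C(C)(C)C
F8 | step 8 | ring B C5 primary alcohol (C5 CH2OH) | CC(C)[Si](C(C)C)(C(C)C)OC1=CC[C@@H](CO)[C@](C)(C(=O)OCC)[C@H]1CO[Si](c1ccccc1)(c1ccccc1)C(C)(C)C
F9 | step 21 | C11 alcohol enol triflate | O=S(=O)(OC1=CC[C@H]2[C@](C)(C/C=C/C(C)(C)O)[C@@H](Cl)C[C@H](O)[C@]2(C)[C@H]1CO)C(F)(F)F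
F10 | step 21 | C11 aldehyde enol triflate | O=S(=O)(OC1=CC[C@H]2[C@](C)(C/C=C/C(C)(C)O)[C@@H](Cl)C[C@H](O)[C@]2(C)[C@H]1C=O)C(F)(F)F
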